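**Assumption:** the SMILES is read as the (7R,8R)-threo isomer, (1R,2R) in propane-1,3-diol numbering; (S)-4-benzyl-2-oxazolidinone, TBSCl and pinacolborane are bought reagents whose atoms do not end up in the target.

## Retrosynthetic overview

1. Target ⇐ bis-TBS diol ⇐ aldol adduct: the C7–C8 bond and both stereocentres come from one late Evans syn-aldol between the ring A aldehyde (O-TBS-vanillin) and the ring B aryloxyacetyl imide; only auxiliary removal and desilylation follow.
2. Ring B imide ⇐ O-TBS-sinapyl phenol + N-bromoacetyl oxazolidinone (C8 and C9 from bromoacetyl bromide), joined by a Williamson C–O bond formation.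
3. O-TBS-sinapyl phenol ⇐ 4-bromo-2,6-dimethoxyphenol (from resorcinol: methylation, ortho-lithiation/hydroxylation, bromination) + E-alkenylboronate (from propargyl alcohol), joined by Suzuki coupling.
4. Ring A aldehyde ⇐ catechol (mono-methylation, para-bromination, silylation, Br/Li exchange–DMF).
5. No ring is constructed: both benzene rings are bought intact (catechol becomes ring A, resorcinol becomes ring B).

## Route

**Step 1**
Reactants: 1 catechol (benzene-1,2-diol)
Product: 2 guaiacol (2-methoxyphenol)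
Conditions: MeI (0.8 equiv), K2CO3, acetone, reflux
Reagents that add atoms: iodomethane CI
Why: Williamson ether synthesis with MeI as the limiting reagent, so the mono-ether dominates and is separated from unreacted catechol (water-soluble) and a little veratrole (neutral) by extraction and distillation.

**Step 2**
Reactants: 2 guaiacol
Product: 3 4-bromo-2-methoxyphenol
Conditions: NBS (1.0 equiv), MeCN, 0 °C → rt
Reagents that add atoms: N-bromosuccinimide O=C1CCC(=O)N1Br
Why: Electrophilic aromatic bromination in which the free hydroxyl is the stronger director, so bromine enters para to OH rather than para to OMe.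

**Step 3**
Reactants: 3 4-bromo-2-methoxyphenol
Product: 4 (4-bromo-2-methoxyphenoxy)(tert-butyl)dimethylsilane
Conditions: TBSCl, imidazole, DMF, rt
Reagents that add atoms: tert-butyldimethylsilyl chloride CC(C)(C)[Si](C)(C)Cl
Why: Imidazole-promoted silylation masks the acidic phenol before the organolithium step and installs the group that fluoride removes at the very end.

**Step 4**
Reactants: 4 (4-bromo-2-methoxyphenoxy)(tert-butyl)dimethylsilane
Product: 7 4-(tert-butyldimethylsilyloxy)-3-methoxybenzaldehyde, via aryllithium 5 (not isolated), via lithium hemiaminal alkoxide 6 (not isolated)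
Conditions: n-BuLi, THF, −78 °C; DMF, −78 → 0 °C; aq NH4Cl
Reagents that add atoms: N,N-dimethylformamide CN(C)C=O
Why: Bromine–lithium exchange at −78 °C outruns attack on the aryl silyl ether, and the aryllithium adds to DMF to give a stable tetrahedral adduct that collapses to the aldehyde only on work-up (Bouveault-type formylation).

**Step 5**
Reactants: 8 prop-2-yn-1-ol (propargyl alcohol)
Product: 9 tert-butyldimethyl(prop-2-yn-1-yloxy)silane
Conditions: TBSCl, imidazole, CH2Cl2, 0 °C → rt
Reagents that add atoms: tert-butyldimethylsilyl chloride CC(C)(C)[Si](C)(C)Cl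
Why: Standard imidazole-promoted silylation of a primary alcohol.

**Step 6**
Reactants: 9 tert-butyldimethyl(prop-2-yn-1-yloxy)silane
Product: 10 (E)-tert-butyldimethyl{[3-(4,4,5,5-tetramethyl-1,3,2-dioxaborolan-2-yl)prop-2-en-1-yl]oxy}silane
Conditions: pinacolborane (1.1 equiv), Cp2Zr(H)Cl (5 mol %), Et3N (10 mol %), neat, 60 °C
Reagents that add atoms: pinacolborane CC1(C)OBOC1(C)C
Why: Zirconium-hydride-catalysed syn-hydroboration of the terminal alkyne places boron on the terminal carbon and gives only the E-alkenylboronate.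

**Step 7**
Reactants: 11 resorcinol (benzene-1,3-diol)
Product: 12 1,3-dimethoxybenzene
Conditions: MeI (2.5 equiv), K2CO3, acetone, reflux
Reagents that add atoms: iodomethane CI
Why: Exhaustive Williamson O-methylation under weakly basic aprotic conditions, where O-alkylation outruns C-alkylation of resorcinol.

**Step 8**
Reactants: 12 1,3-dimethoxybenzene
Product: 15 2,6-dimethoxyphenol, via 2-lithio-1,3-dimethoxybenzene 13 (not isolated), via lithium aryltrimethoxyborate 14 (not isolated)
Conditions: n-BuLi, THF, 0 °C → rt; B(OMe)3, −78 °C → rt; AcOH, 30% H2O2, 0 °C → rt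
Reagents that add atoms: hydrogen peroxide OO
Why: Directed ortho-metalation occurs at C2 between the two methoxy groups, and the aryllithium is trapped by B(OMe)3 and oxidised by H2O2 (1,2-aryl shift from boron to oxygen), so the hydroxyl lands exactly at that position.

**Step 9**
Reactants: 15 2,6-dimethoxyphenol
Product: 16 4-bromo-2,6-dimethoxyphenol
Conditions: NBS (1.0 equiv), NaH (cat.), CHCl3, −45 °C → rt
Reagents that add atoms: N-bromosuccinimide O=C1CCC(=O)N1Br
Why: Electrophilic aromatic bromination in which both positions ortho to OH are blocked by OMe, so the phenol directs bromine to the free para position, and the low temperature limits oxidation to quinones.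

**Step 10**
Reactants: 16 4-bromo-2,6-dimethoxyphenol; 10 (E)-alkenylboronate
Product: 17 4-[(E)-3-(tert-butyldimethylsilyloxy)prop-1-en-1-yl]-2,6-dimethoxyphenol
Conditions: Pd(OAc)2 (3 mol %), SPhos (6 mol %), K3PO4 (3 equiv), THF/H2O 10:1, 60 °C
Reagents that add atoms: none
Why: Suzuki–Miyaura coupling in which the electron-rich biaryl phosphine lets zerovalent palladium insert into the electron-rich C–Br bond even as the phenoxide, and transmetalation/reductive elimination keep the E geometry of the boronate.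

**Step 11**
Reactants: 18 bromoacetyl bromide
Product: 19 (S)-4-benzyl-3-(2-bromoacetyl)oxazolidin-2-one
Conditions: (S)-4-benzyl-2-oxazolidinone, n-BuLi, THF, −78 °C; then 18, −78 → 0 °C
Reagents that add atoms: (S)-4-benzyl-2-oxazolidinone O=C1N[C@@H](Cc2ccccc2)CO1
Why: N-Acylation of the lithiated oxazolidinone by the acid bromide, which at −78 °C is far more electrophilic than the CH2Br carbon; the auxiliary stereocentre is not touched.

**Step 12**
Reactants: 17 4-[(E)-3-(tert-butyldimethylsilyloxy)prop-1-en-1-yl]-2,6-dimethoxyphenol; 19 (S)-4-benzyl-3-(2-bromoacetyl)oxazolidin-2-one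
Product: 20 (S)-4-benzyl-3-(2-{4-[(E)-3-(tert-butyldimethylsilyloxy)prop-1-en-1-yl]-2,6-dimethoxyphenoxy}acetyl)oxazolidin-2-one
Conditions: K2CO3 (1.5 equiv), MeCN, rt
Reagents that add atoms: none
Why: Williamson etherification (SN2) of the phenoxide at the carbonyl-activated primary bromide, which is faster than attack at the imide carbonyl, and K2CO3 is too weak to enolise the product.

**Step 13**
Reactants: 20 (S)-4-benzyl-3-(2-{4-[(E)-3-(tert-butyldimethylsilyloxy)prop-1-en-1-yl]-2,6-dimethoxyphenoxy}acetyl)oxazolidin-2-one; 7 4-(tert-butyldimethylsilyloxy)-3-methoxybenzaldehyde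
Product: 23 (S)-4-benzyl-3-[(2S,3R)-3-[4-(tert-butyldimethylsilyloxy)-3-methoxyphenyl]-2-{4-[(E)-3-(tert-butyldimethylsilyloxy)prop-1-en-1-yl]-2,6-dimethoxyphenoxy}-3-hydroxypropanoyl]oxazolidin-2-one, via Z-boron enolate 21 (not isolated), via boron aldolate 22 (not isolated)
Conditions: Bu2BOTf (1.2 equiv), iPr2NEt (1.4 equiv), CH2Cl2, −78 → 0 °C; 7, −78 → 0 °C; pH 7 buffer, MeOH, 30% H2O2, 0 °C
Reagents that add atoms: none
Why: Evans syn-aldol in which Bu2BOTf/iPr2NEt give the Z-boron enolate, which reacts through a chair Zimmerman–Traxler transition state with the auxiliary carbonyl dipole opposed to the enolate C–O, so the aldehyde meets the face away from the benzyl group and both new centres are set at once as (2S,3R), the syn (threo) pair whose absolute configuration is fixed by the (S)-auxiliary; H2O2 then cleaves the O–B bond of the aldolate.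

**Step 14**
Reactants: 23 aldol adduct
Product: 24 (1R,2R)-1-[4-(tert-butyldimethylsilyloxy)-3-methoxyphenyl]-2-{4-[(E)-3-(tert-butyldimethylsilyloxy)prop-1-en-1-yl]-2,6-dimethoxyphenoxy}propane-1,3-diol
Conditions: LiBH4 (2 equiv), MeOH (2 equiv), THF, 0 °C
Reagents that add atoms: none
Why: Reductive cleavage of the N-acyloxazolidinone by hydride attack at the exocyclic imide carbonyl releases the auxiliary and gives the primary alcohol without touching either stereocentre (the descriptor at the aryloxy carbon changes from S to R only because the CIP priorities change), while the alkene and silyl ethers are inert to LiBH4.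

**Step 15**
Reactants: 24 bis-TBS diol
Product: 25 (1R,2R)-1-(4-hydroxy-3-methoxyphenyl)-2-{4-[(E)-3-hydroxyprop-1-en-1-yl]-2,6-dimethoxyphenoxy}propane-1,3-diol (target)
Conditions: Bu4NF (2.5 equiv), AcOH (2.5 equiv), THF, 0 °C → rt
Reagents that add atoms: none
Why: Fluoride-driven desilylation (strong Si–F bond) removes both the aryl and the allylic TBS groups, and the AcOH buffer keeps the freed p-hydroxybenzyl alcohol from forming a quinone methide, so C7 and C8 stay intact.

## Compound list

1 | catechol (benzene-1,2-diol) | Oc1ccccc1O | starting material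
2 | guaiacol (2-methoxyphenol) | COc1ccccc1O | intermediate
3 | 4-bromo-2-methoxyphenol | COc1cc(Br)ccc1O | intermediate
4 | (4-bromo-2-methoxyphenoxy)(tert-butyl)dimethylsilane | COc1cc(Br)ccc1O[Si](C)(C)C(C)(C)C | intermediate
5 | [4-(tert-butyldimethylsilyloxy)-3-methoxyphenyl]lithium (not isolated) | [Li]c1ccc(O[Si](C)(C)C(C)(C)C)c(OC)c1 | intermediate
6 | lithium [4-(tert-butyldimethylsilyloxy)-3-methoxyphenyl](dimethylamino)methanolate (racemic, not isolated) | [Li+].CN(C)C([O-])c1ccc(O[Si](C)(C)C(C)(C)C)c(OC)c1 | intermediate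
7 | 4-(tert-butyldimethylsilyloxy)-3-methoxybenzaldehyde | COc1cc(C=O)ccc1O[Si](C)(C)C(C)(C)C | intermediate
8 | prop-2-yn-1-ol | C#CCO | starting material
9 | tert-butyldimethyl(prop-2-yn-1-yloxy)silane | C#CCO[Si](C)(C)C(C)(C)C | intermediate
10 | (E)-tert-butyldimethyl{[3-(4,4,5,5-tetramethyl-1,3,2-dioxaborolan-2-yl)prop-2-en-1-yl]oxy}silane | CC(C)(C)[Si](C)(C)OC/C=C/B1OC(C)(C)C(C)(C)O1 | intermediate
11 | resorcinol (benzene-1,3-diol) | Oc1cccc(O)c1 | starting material
12 | 1,3-dimethoxybenzene | COc1cccc(OC)c1 | intermediate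
13 | (2,6-dimethoxyphenyl)lithium (not isolated) | [Li]c1c(OC)cccc1OC | intermediate
14 | lithium (2,6-dimethoxyphenyl)trimethoxyborate (not isolated) | [Li+].CO[B-](OC)(OC)c1c(OC)cccc1OC | intermediate
15 | 2,6-dimethoxyphenol | COc1cccc(OC)c1O | intermediate
16 | 4-bromo-2,6-dimethoxyphenol | COc1cc(Br)cc(OC)c1O | intermediate
17 | 4-[(E)-3-(tert-butyldimethylsilyloxy)prop-1-en-1-yl]-2,6-dimethoxyphenol | COc1cc(/C=C/CO[Si](C)(C)C(C)(C)C)cc(OC)c1O | intermediate
18 | bromoacetyl bromide | BrCC(Br)=O | starting material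
19 | (S)-4-benzyl-3-(2-bromoacetyl)oxazolidin-2-one | O=C(CBr)N1C(=O)OC[C@@H]1Cc1ccccc1 | intermediate
20 | (S)-4-benzyl-3-(2-{4-[(E)-3-(tert-butyldimethylsilyloxy)prop-1-en-1-yl]-2,6-dimethoxyphenoxy}acetyl)oxazolidin-2-one | COc1cc(/C=C/CO[Si](C)(C)C(C)(C)C)cc(OC)c1OCC(=O)N1C(=O)OC[C@@H]1Cc1ccccc1 | intermediate
21 | (S)-4-benzyl-3-[(Z)-1-(dibutylboranyloxy)-2-{4-[(E)-3-(tert-butyldimethylsilyloxy)prop-1-en-1-yl]-2,6-dimethoxyphenoxy}ethenyl]oxazolidin-2-one (Z-boron enolate, not isolated) | CCCCB(CCCC)O/C(=C\Oc1c(OC)cc(/C=C/CO[Si](C)(C)C(C)(C)C)cc1OC)N1C(=O)OC[C@@H]1Cc1ccccc1 | intermediate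
22 | O-dibutylboranyl aldolate of 23, (2S,3R), auxiliary (S) (not isolated) | COc1cc([C@@H](OB(CCCC)CCCC)[C@@H](C(=O)N2C(=O)OC[C@@H]2Cc2ccccc2)Oc2c(OC)cc(/C=C/CO[Si](C)(C)C(C)(C)C)cc2OC)ccc1O[Si](C)(C)C(C)(C)C | intermediate
23 | (S)-4-benzyl-3-[(2S,3R)-3-[4-(tert-butyldimethylsilyloxy)-3-methoxyphenyl]-2-{4-[(E)-3-(tert-butyldimethylsilyloxy)prop-1-en-1-yl]-2,6-dimethoxyphenoxy}-3-hydroxypropanoyl]oxazolidin-2-one | COc1cc([C@@H](O)[C@@H](C(=O)N2C(=O)OC[C@@H]2Cc2ccccc2)Oc2c(OC)cc(/C=C/CO[Si](C)(C)C(C)(C)C)cc2OC)ccc1O[Si](C)(C)C(C)(C)C | intermediate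
24 | (1R,2R)-1-[4-(tert-butyldimethylsilyloxy)-3-methoxyphenyl]-2-{4-[(E)-3-(tert-butyldimethylsilyloxy)prop-1-en-1-yl]-2,6-dimethoxyphenoxy}propane-1,3-diol | COc1cc([C@@H](O)[C@@H](CO)Oc2c(OC)cc(/C=C/CO[Si](C)(C)C(C)(C)C)cc2OC)ccc1O[Si](C)(C)C(C)(C)C | intermediate
25 | (1R,2R)-1-(4-hydroxy-3-methoxyphenyl)-2-{4-[(E)-3-hydroxyprop-1-en-1-yl]-2,6-dimethoxyphenoxy}propane-1,3-diol (CNP0166461.2; threo, 7R,8R) | COc1cc([C@@H](O)[C@@H](CO)Oc2c(OC)cc(/C=C/CO)cc2OC)ccc1O | target

## Step count and risks

Total step count: 15.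
Longest linear sequence: 8 steps (7 → 8 → 9 → 10 → 12 → 13 → 14 → 15, from resorcinol). The other branches are catechol (steps 1–4), propargyl alcohol (steps 5–6) and bromoacetyl bromide (step 11).

The three steps most likely to fail:

**Step 10 (Suzuki coupling on a free, very electron-rich bromophenol).** Oxidative addition may be slow and the boronate may protodeboronate; the preceding bromination is also the least clean aromatic substitution. The fallback sets out from 15 and comes back at 17, avoiding both the bromide and palladium. Duff formylation of 15 (hexamethylenetetramine, CF3CO2H, reflux, then aq HCl) gives syringaldehyde F1. Wittig olefination with Ph3P=CHCO2Et in hot toluene gives ethyl (E)-sinapate F2. iBu2AlH in toluene at 0 °C reduces the ester to sinapyl alcohol F3. Double silylation (TBSCl, imidazole, DMF) gives the bis-TBS ether F4, and K2CO3 in MeOH cleaves only its aryl silyl ether to give 17.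

**Step 12 (phenoxide alkylation with the bromoacetyl imide).** The phenoxide may attack the imide carbonyl and strip the auxiliary instead of displacing bromide. The fallback sets out from 17 and comes back at 20, attaching the auxiliary last. Alkylation of 17 with methyl bromoacetate and K2CO3 in acetone gives the methyl aryloxyacetate F5. LiOH in THF/H2O gives the aryloxyacetic acid F6. tBuCOCl/Et3N in THF at −20 °C gives the mixed pivalic anhydride F7, which lithiated (S)-4-benzyl-2-oxazolidinone acylates at −78 °C on the less hindered carbonyl to give 20.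

**Step 13 (Evans aldol).** The bulky 2,6-dimethoxyaryloxy enolate and the electron-rich aldehyde may react sluggishly or with eroded syn selectivity, and Bu2BOTf could ionise the allylic silyl ether. The fallback sets out from 17 and 7 and comes back at 24; it sets the stereocentres by catalytic reduction instead of an auxiliary. Alkylation of 17 with ethyl bromoacetate/K2CO3 gives the ethyl aryloxyacetate F8. LiN(iPr)2 in THF at −78 °C gives its lithium enolate F9, which adds to 7 to give the racemic erythro/threo β-hydroxy ester F10. Dess–Martin periodinane oxidises this to the racemic α-aryloxy β-keto ester F11. Asymmetric transfer hydrogenation with dynamic kinetic resolution (RuCl[(S,S)-TsDPEN](p-cymene), HCO2H/Et3N, the catalyst enantiomer that gives (S)-1-phenylethanol from acetophenone) reduces the rapidly epimerising keto ester to the syn-(2S,3R) hydroxy ester F12. LiBH4 reduction of the ester gives 24.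

## Further compounds

F1 | step 10 | syringaldehyde (4-hydroxy-3,5-dimethoxybenzaldehyde) | COc1cc(C=O)cc(OC)c1O
F2 | step 10 | ethyl (E)-sinapate [ethyl (E)-3-(4-hydroxy-3,5-dimethoxyphenyl)prop-2-enoate] | CCOC(=O)/C=C/c1cc(OC)c(O)c(OC)c1
F3 | step 10 | sinapyl alcohol [4-[(E)-3-hydroxyprop-1-en-1-yl]-2,6-dimethoxyphenol] | COc1cc(/C=C/CO)cc(OC)c1O
F4 | step 10 | tert-butyl{4-[(E)-3-(tert-butyldimethylsilyloxy)prop-1-en-1-yl]-2,6-dimethoxyphenoxy}dimethylsilane | COc1cc(/C=C/CO[Si](C)(C)C(C)(C)C)cc(OC)c1O[Si](C)(C)C(C)(C)C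
F5 | step 12 | methyl 2-{4-[(E)-3-(tert-butyldimethylsilyloxy)prop-1-en-1-yl]-2,6-dimethoxyphenoxy}acetate | COC(=O)COc1c(OC)cc(/C=C/CO[Si](C)(C)C(C)(C)C)cc1OC
F6 | step 12 | 2-{4-[(E)-3-(tert-butyldimethylsilyloxy)prop-1-en-1-yl]-2,6-dimethoxyphenoxy}acetic acid | OC(=O)COc1c(OC)cc(/C=C/CO[Si](C)(C)C(C)(C)C)cc1OC
F7 | step 12 | mixed anhydride of F6 with pivalic acid | CC(C)(C)C(=O)OC(=O)COc1c(OC)cc(/C=C/CO[Si](C)(C)C(C)(C)C)cc1OC
F8 | step 13 | ethyl 2-{4-[(E)-3-(tert-butyldimethylsilyloxy)prop-1-en-1-yl]-2,6-dimethoxyphenoxy}acetate | CCOC(=O)COc1c(OC)cc(/C=C/CO[Si](C)(C)C(C)(C)C)cc1OC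
F9 | step 13 | lithium enolate of F8 (enolate geometry not defined) | [Li+].CCOC([O-])=COc1c(OC)cc(/C=C/CO[Si](C)(C)C(C)(C)C)cc1OC
F10 | step 13 | ethyl 3-[4-(tert-butyldimethylsilyloxy)-3-methoxyphenyl]-2-{4-[(E)-3-(tert-butyldimethylsilyloxy)prop-1-en-1-yl]-2,6-dimethoxyphenoxy}-3-hydroxypropanoate (racemic erythro/threo mixture) | CCOC(=O)C(Oc1c(OC)cc(/C=C/CO[Si](C)(C)C(C)(C)C)cc1OC)C(O)c1ccc(O[Si](C)(C)C(C)(C)C)c(OC)c1
F11 | step 13 | ethyl 3-[4-(tert-butyldimethylsilyloxy)-3-methoxyphenyl]-2-{4-[(E)-3-(tert-butyldimethylsilyloxy)prop-1-en-1-yl]-2,6-dimethoxyphenoxy}-3-oxopropanoate (racemic) | CCOC(=O)C(Oc1c(OC)cc(/C=C/CO[Si](C)(C)C(C)(C)C)cc1OC)C(=O)c1ccc(O[Si](C)(C)C(C)(C)C)c(OC)c1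
F12 | step 13 | ethyl (2S,3R)-3-[4-(tert-butyldimethylsilyloxy)-3-methoxyphenyl]-2-{4-[(E)-3-(tert-butyldimethylsilyloxy)prop-1-en-1-yl]-2,6-dimethoxyphenoxy}-3-hydroxypropanoate | COc1cc([C@@H](O)[C@@H](C(=O)OCC)Oc2c(OC)cc(/C=C/CO[Si](C)(C)C(C)(C)C)cc2OC)ccc1O[Si](C)(C)C(C)(C)C
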